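Numbering follows the geranyllinalool chain (C1 vinyl CH2, C3 carbinol, C15 C–Cl). Everything rests on the 1,4-relation between the ether oxygen on C10 and C7 across the cyclohexane ring C6–C7–C8–C9–C10–C11. A Lewis acid opens an acyclic (10S,11S)-10,11-epoxide at C11 with the 6E-alkene (C6–C11 bond) and the oxygen left on C10 traps the C7 cation: one operation closes the carbocycle and the O–C7 bridge of the 7-oxabicyclo[2.2.1]heptane and sets C6, C7 and C11. The precursor is 10,11-epoxygeranyllinalyl acetate, made from farnesol and a prenyl unit; the C14/C15 bromide–chloride pair is added afterwards to the only remaining trisubstituted alkene.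

Key step: step 7

Remark: the D-fructose-derived Shi ketone is assumed to give the 14R epoxide (spiro transition-state model); if the sense were the opposite, the ketone from L-fructose would be used.

Step 1
Reactants: 1 (2E,6E)-farnesol
Product: 2 (2S,3S)-2,3-epoxyfarnesol
Conditions: Ti(OiPr)4 (10 mol %), L-(+)-diethyl tartrate (12 mol %), t-BuOOH, 4 Å molecular sieves, CH2Cl2, −20 °C
Reagents that add atoms: tert-butyl hydroperoxide CC(C)(C)OO
Why: Sharpless asymmetric epoxidation reaches only the allylic 2,3-alkene, and the L-(+)-tartrate catalyst should deliver oxygen to the face that gives the (2S,3S)-epoxide, whose C3 becomes the 3S carbinol centre of the target.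

Step 2
Reactants: 2 (2S,3S)-2,3-epoxyfarnesol
Product: 4 (3S,6E)-nerolidol, via epoxy iodide 3 (not isolated)
Conditions: PPh3, I2, imidazole, THF, 0 °C; then Zn dust, AcOH, EtOH, rt
Reagents that add atoms: none
Why: Appel-type iodination of the primary alcohol followed by zinc-induced reductive opening of the 2,3-epoxy iodide (β-elimination of the organozinc) should transpose the allylic system to the tertiary vinyl carbinol; the C3–O bond is never broken, so the configuration is kept.

Step 3
Reactants: 4 (3S,6E)-nerolidol
Product: 5 (3S,6E,10E)-12-hydroxynerolidol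
Conditions: SeO2 (30 mol %), t-BuOOH, salicylic acid (10 mol %), CH2Cl2, 0 °C to rt
Reagents that add atoms: tert-butyl hydroperoxide CC(C)(C)OO
Why: SeO2-catalysed allylic oxidation (ene reaction, then [2,3]-shift) should occur, as is usual for polyprenyl chains, at the E-methyl group of the terminal trisubstituted alkene and give the 10E allylic alcohol; some internal oxidation and over-oxidation to the enal are expected and would be removed by chromatography.

Step 4
Reactants: 5 (3S,6E,10E)-12-hydroxynerolidol
Product: 6 (3S,6E,10S,11S)-10,11-epoxy-12-hydroxy-10,11-dihydronerolidol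
Conditions: Ti(OiPr)4 (20 mol %), L-(+)-diethyl tartrate (24 mol %), t-BuOOH, 4 Å molecular sieves, CH2Cl2, −25 °C
Reagents that add atoms: tert-butyl hydroperoxide CC(C)(C)OO
Why: the hydroxyl-directed Sharpless asymmetric epoxidation should touch only the 10,11-alkene next to the primary allylic alcohol (the tertiary vinyl carbinol is a very slow substrate and the 6,7-alkene has no directing group), and L-(+)-tartrate should give the (10S,11S)-epoxide that carries the stereocentres for C10 and C11.

Step 5
Reactants: 6 (3S,6E,10S,11S)-10,11-epoxy-12-hydroxy-10,11-dihydronerolidol; 7 prenylmagnesium chloride (3-methylbut-2-enylmagnesium chloride, C5H9MgCl)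
Product: 9 (3S,6E,10S,11S)-10,11-epoxy-10,11-dihydrogeranyllinalool, via primary triflate 8 (not isolated)
Conditions: Tf2O (1.05 equiv), 2,6-lutidine, CH2Cl2, −78 °C; then 7 (4 equiv), CuI (10 mol %), THF, −78 to −40 °C
Reagents that add atoms: none
Why: the primary hydroxyl should be triflated selectively in the cold and the triflate displaced in a copper-catalysed Grignard cross-coupling at sp3 carbon, in which prenyl-copper species bond through the unsubstituted CH2 terminus; the hindered trisubstituted epoxide should not open at this temperature and no stereocentre is touched (the tertiary alkoxide consumes one equivalent of 7).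

Step 6
Reactants: 9 (3S,6E,10S,11S)-10,11-epoxy-10,11-dihydrogeranyllinalool
Product: 10 (3S,6E,10S,11S)-10,11-epoxy-10,11-dihydrogeranyllinalyl acetate
Conditions: Ac2O, Et3N, DMAP (20 mol %), CH2Cl2, 35 °C
Reagents that add atoms: acetic anhydride CC(=O)OC(C)=O
Why: DMAP-catalysed acylation of the tertiary alcohol under basic conditions leaves the epoxide intact and turns the C3 oxygen into a poor nucleophile for the next step.

Step 7
Reactants: 10 (3S,6E,10S,11S)-10,11-epoxy-10,11-dihydrogeranyllinalyl acetate
Product: 11 (3S,6S,7R,10S,11S)-7,10-epoxy-bridged cyclization product (C3 acetate; 7-oxabicyclo[2.2.1]heptane with methyl on bridgehead C7, exo C6 chain, exo C11 methyl and endo 4-methylpent-3-enyl on C11)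
Conditions: BF3·OEt2 (0.3 equiv), CH2Cl2, −78 °C; then Et3N
Reagents that add atoms: none
Why: BF3 activates the oxirane, the 6E-alkene attacks the tertiary carbon C11 from the side opposite the C11–O bond through a chair-like transition state, and the tertiary C7 cation so formed is taken up by the oxygen that stays on C10 once the ring reaches a boat, which makes the O–C7 bond. The closest known reaction type is the Lewis-acid cyclization of 5,6-unsaturated trisubstituted oxiranes, in which 7-oxabicyclo[2.2.1]heptanes of the 1,4-cineole type arise by this same oxygen capture. The cyclohexane closes 6-endo with respect to both the alkene and the oxirane, and the two oxolane rings close together by transannular 1,4-capture of the cation. C11 is controlled by inversion of the 11S epoxide carbon and C10 is carried over unchanged; C6 is controlled by the chair fold, in which the E-alkene places the C5 chain equatorial and therefore cis to oxygen (exo in the bicycle); C7 is controlled by the bridge, which can form on one face only. The step needs Markovnikov opening at C11 (secured by the trisubstituted oxirane), attack by the 6,7-alkene and not by the 14,15-alkene (which could reach C11 only through a four-membered ring), and oxygen capture in place of proton loss (non-basic medium at −78 °C). The C3 oxygen, which as a free alcohol would close a tetrahydropyran onto C7, is kept out by the acetate.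

Step 8
Reactants: 11 bridged cyclization product (C3 acetate)
Product: 12 (14R)-14,15-epoxide of 11
Conditions: Shi ketone (D-fructose-derived, 30 mol %), KHSO5 (as Oxone, 2KHSO5·KHSO4·K2SO4), K2CO3, Bu4NHSO4, Na2B4O7 buffer (pH 10.5), MeCN/CH2(OMe)2/H2O, 0 °C
Reagents that add atoms: potassium peroxymonosulfate [K+].[O-]S(=O)(=O)OO
Why: Shi asymmetric epoxidation by the chiral dioxirane should take place at the only electron-rich trisubstituted alkene left (the vinyl group is inert) and set C14 as R through the spiro transition state.

Step 9
Reactants: 12 (14R)-14,15-epoxide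
Product: 13 (14R)-15-bromo-14-hydroxy compound (tertiary bromide, secondary alcohol; C3 acetate)
Conditions: 48 % aq HBr (1.1 equiv), THF, −15 °C
Reagents that add atoms: hydrogen bromide Br
Why: acid-promoted Markovnikov opening of the trisubstituted epoxide puts bromide on the tertiary carbon C15 and leaves the C14–O bond, and with it the 14R centre, untouched; the short cold exposure should spare the tertiary allylic acetate and the bridged ether.

Step 10
Reactants: 13 (14R)-15-bromo-14-hydroxy compound
Product: 14 acetate of the target ((14S)-14-bromo-15-chloro; C3 acetate)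
Conditions: SOCl2 (1.5 equiv), pyridine (3 equiv), CH2Cl2, −20 to 0 °C
Reagents that add atoms: thionyl chloride O=S(Cl)Cl
Why: deoxychlorination with neighbouring-group participation: the chlorosulfite on C14 is expelled by the vicinal anti bromine to give a bromonium ion (1,2-bromine shift with inversion at C14, 14R-OH to 14S-Br), and chloride should open this ion at the tertiary carbon C15 as in a Markovnikov bromochlorination.

Step 11
Reactants: 14 acetate of the target
Product: 15 target
Conditions: i-Bu2AlH (2.5 equiv), CH2Cl2, −78 °C; then aq KNaC4H4O6
Reagents that add atoms: none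
Why: reductive cleavage of the hindered tertiary acetate at −78 °C avoids base, so that the secondary bromide and the tertiary chloride should not be eliminated; no stereocentre is touched.

Compound list
1 | (2E,6E)-farnesol | OC/C=C(\C)CC/C=C(\C)CCC=C(C)C | starting material
2 | (2S,3S)-2,3-epoxyfarnesol | OC[C@@H]1O[C@@]1(C)CC/C=C(\C)CCC=C(C)C | intermediate
3 | (2R,3S)-2,3-epoxyfarnesyl iodide (same spatial arrangement as 2) | IC[C@@H]1O[C@@]1(C)CC/C=C(\C)CCC=C(C)C | intermediate
4 | (3S,6E)-nerolidol | C=C[C@@](C)(O)CC/C=C(\C)CCC=C(C)C | intermediate
5 | (3S,6E,10E)-12-hydroxynerolidol [(2E,6E,10S)-2,6,10-trimethyldodeca-2,6,11-triene-1,10-diol] | C=C[C@@](C)(O)CC/C=C(\C)CC/C=C(\C)CO | intermediate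
6 | (3S,6E,10S,11S)-10,11-epoxy-12-hydroxy-10,11-dihydronerolidol (C9 and C12 trans on the oxirane) | C=C[C@@](C)(O)CC/C=C(\C)CC[C@@H]1O[C@@]1(C)CO | intermediate
7 | prenylmagnesium chloride (3-methylbut-2-enylmagnesium chloride) | CC(C)=CC[Mg]Cl | starting material
8 | 12-O-triflate of 6 | C=C[C@@](C)(O)CC/C=C(\C)CC[C@@H]1O[C@@]1(C)COS(=O)(=O)C(F)(F)F | intermediate
9 | (3S,6E,10S,11S)-10,11-epoxy-10,11-dihydrogeranyllinalool | C=C[C@@](C)(O)CC/C=C(\C)CC[C@@H]1O[C@@]1(C)CCC=C(C)C | intermediate
10 | (3S,6E,10S,11S)-10,11-epoxy-10,11-dihydrogeranyllinalyl acetate | C=C[C@@](C)(OC(C)=O)CC/C=C(\C)CC[C@@H]1O[C@@]1(C)CCC=C(C)C | intermediate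
11 | (3S,6S,7R,10S,11S)-bridged ether acetate with 4-methylpent-3-enyl on C11 | C=C[C@@](C)(OC(C)=O)CC[C@H]1[C@](C)(CCC=C(C)C)[C@@H]2CC[C@@]1(C)O2 | intermediate
12 | (14R)-14,15-epoxide of 11 | C=C[C@@](C)(OC(C)=O)CC[C@H]1[C@](C)(CC[C@H]2OC2(C)C)[C@@H]3CC[C@@]1(C)O3 | intermediate
13 | (14R)-15-bromo-14-hydroxy compound (C3 acetate) | C=C[C@@](C)(OC(C)=O)CC[C@H]1[C@](C)(CC[C@@H](O)C(C)(C)Br)[C@@H]2CC[C@@]1(C)O2 | intermediate
14 | acetate of the target ((14S)-14-bromo-15-chloro) | C=C[C@@](C)(OC(C)=O)CC[C@H]1[C@](C)(CC[C@H](Br)C(C)(C)Cl)[C@@H]2CC[C@@]1(C)O2 | intermediate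
15 | target (3S,6S,7R,10S,11S,14S) | C=C[C@@](C)(O)CC[C@H]1[C@](C)(CC[C@H](Br)C(C)(C)Cl)[C@@H]2CC[C@@]1(C)O2 | target

Total step count: 11. Longest linear sequence: 11 steps (1 to 15).

Steps most likely to fail

Step 7. The C7 cation may lose a proton (to the exocyclic or ring alkene) or be intercepted by the side-chain 14,15-alkene before the ring reaches the boat in which oxygen can bond to C7. The fallback sets out from 10 and closes the bridge in a separate operation. Cyclization under conditions that favour proton loss (MeAlCl2, CH2Cl2, −78 °C) should give the exocyclic alkenol F1, in which C6, C10 and C11 are already set. Iodoetherification (I2, NaHCO3, MeCN, 0 °C) then lets the C10 hydroxyl add to C7 in the Markovnikov sense and gives the iodomethyl ether F2. Removal of iodine with Bu3SnH and AIBN (toluene, 80 °C) comes back to the route at 11.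

Step 10. The activated alcohol or the tertiary bromide may be lost by elimination, or chloride may substitute directly at C14 without bromine migration, which would erode regio- and stereochemical purity. The fallback sets out from 13 and separates activation from ionization. The alcohol is first converted into the mesylate F4 (MsCl, Et3N, CH2Cl2, −20 °C). Solvolysis of F4 in (CF3)2CHOH with Et4NCl at rt should then form the same bromonium ion by bromine-assisted ionization in a non-nucleophilic ionizing solvent; chloride opens it at C15 and the route is rejoined at 14.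

Step 5. Displacement at C12, which sits next to the fully substituted epoxide carbon, may be slow, and the prenyl unit may couple through its tertiary end or the epoxide may open. The fallback sets out from triflate 8 and uses allylmagnesium bromide (C3H5MgBr) with CuI (THF, −78 °C), a smaller nucleophile without regiochemical ambiguity, to give the allyl epoxide F3. Cross-metathesis of F3 with 2-methylbut-2-ene (second-generation Grubbs catalyst, CH2Cl2, 40 °C) then builds the trisubstituted terminus and comes back to the route at 9; the hindered vinyl carbinol and the 6,7-alkene should not take part.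

Further compounds
F1 | step 7 | exocyclic alkenol (C7 methylidene, free C10 hydroxyl, C3 acetate) | C=C[C@@](C)(OC(C)=O)CC[C@H]1[C@](C)(CCC=C(C)C)[C@@H](O)CCC1=C
F2 | step 7 | iodomethyl ether (11 with CH2I in place of the C7 methyl) | C=C[C@@](C)(OC(C)=O)CC[C@H]1[C@](C)(CCC=C(C)C)[C@@H]2CC[C@@]1(CI)O2
F3 | step 5 | allyl epoxide (9 with but-3-enyl in place of 4-methylpent-3-enyl on C11) | C=C[C@@](C)(O)CC/C=C(\C)CC[C@@H]1O[C@@]1(C)CCC=C
F4 | step 10 | 14-O-mesylate of 13 | C=C[C@@](C)(OC(C)=O)CC[C@H]1[C@](C)(CC[C@@H](OS(C)(=O)=O)C(C)(C)Br)[C@@H]2CC[C@@]1(C)O2
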